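Ring B (C5–C10) of the target is, in masked form, a 2,3-disubstituted cyclohex-2-enone: C6 bears oxygen and C5=C10 is tetrasubstituted. The plan cuts C5–C6 and C9–C10. The alkene carbons then come from one silyl alkyne that already carries the C4 stereocentre and the side chain, and C6–C9 from a strained cis-2,3-disubstituted cyclobutanone that already carries C7 and C8. One nickel-catalysed alkyne insertion into the C6–C9 bond (strain-release (4+2)) closes ring B as the C6 enone with silicon on C10. The precursors are (2R,3R)-cyclobutanone 8 (acetate arm on C7, PMB ether on C8) and (R)-alkynylsilane 15; everything else is functional-group work.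

Key step: step 9

Numbering used throughout: ring B = C5–C10 with C5=C10; C6 carries the angelate; C7/C8 are the lactone ring fusion (O on C8); C9 is the ring CH2; C14 is the CH2OH on C10; the chain on C5 is C4(H)(CH3)–C3–C2–C1(OH); the lactone is C11(=C13H2)–C12(=O). The target is (4R,6S,7R,8R): cis-fused lactone, C6–O on the face opposite to C8–O.

Remark on spectator groups: the acetate arm is carried as its tert-butyl ester, which can neither acylate a metal alkoxide in step 9 nor lactonise before the hydroxyl-directed reduction in step 11. The silyl group on C10 is exchanged for iodine only after C6 is sp3, because a β-silyl enone resists ipso-iodination.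

Assumption: the absolute configuration of the resolved cyclobutanone 8 is assigned independently (for example by anomalous-dispersion X-ray analysis of a derivative), and (R)-β-citronellene 9 is available in high enantiomeric purity.

Step 1
Reactants: 1 4-methoxybenzyl alcohol; 2 ethyl vinyl ether
Product: 3 4-methoxybenzyl vinyl ether
Conditions: Pd(OAc)2 (cat.), 1,10-phenanthroline (cat.), 2 in excess, CH2Cl2, rt
Reagents that add atoms: none
Why: Transfer vinylation (transetherification) catalysed by divalent palladium exchanges the ethoxy group for the benzylic alkoxide, and the excess of 2 drives the equilibrium.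

Step 2
Reactants: 4 4-tert-butoxy-4-oxobutanoic acid; 3 4-methoxybenzyl vinyl ether
Product: 7 racemic cis-cyclobutanone tert-butyl 2-[(1R*,2R*)-2-(4-methoxybenzyloxy)-4-oxocyclobutyl]acetate, via acid chloride 5 (not isolated), via ketene 6 (not isolated)
Conditions: 1-chloro-N,N,2-trimethylprop-1-en-1-amine, MeCN, 0 °C; then 3 (3 equiv), Et3N, 60 °C; chromatography
Reagents that add atoms: none
Why: The chloroenamine makes the acid chloride under neutral conditions, Et3N generates the monoalkylketene, and thermal ketene–enol ether [2+2] cycloaddition joins the ketene carbonyl carbon to the vinyl CH2 and the ketene α-carbon to the oxygenated carbon, the perpendicular approach being expected to favour the cis isomer (relative configuration of C7/C8), which is separated from the trans isomer.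

Step 3
Reactants: 7 racemic cis-cyclobutanone
Product: 8 tert-butyl 2-[(1R,2R)-2-(4-methoxybenzyloxy)-4-oxocyclobutyl]acetate
Conditions: preparative SFC on amylose tris(3,5-dimethylphenylcarbamate), CO2/i-PrOH
Reagents that add atoms: none
Why: Chromatographic resolution on a chiral stationary phase separates the enantiomers of this rigid, UV-active ketone, and the (1R,2R) enantiomer supplies the absolute configuration of C7 and C8.

Step 4
Reactants: 9 (R)-β-citronellene
Product: 10 (R)-4-methylhex-5-en-1-ol
Conditions: O3 (1 equiv), CH2Cl2/MeOH, −78 °C; NaBH4, −78 °C → rt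
Reagents that add atoms: ozone, [O-][O+]=O
Why: Chemoselective ozonolysis cleaves the electron-rich trisubstituted alkene much faster than the vinyl group, and borohydride reduces the ozonide to the primary alcohol without touching the C4 stereocentre.

Step 5
Reactants: 10 (R)-4-methylhex-5-en-1-ol
Product: 11 (R)-tert-butyldimethyl[(4-methylhex-5-en-1-yl)oxy]silane
Conditions: TBSCl, imidazole, CH2Cl2, rt
Reagents that add atoms: tert-butyldimethylsilyl chloride, CC(C)(C)[Si](C)(C)Cl
Why: Standard silylation of a primary alcohol gives an ether that survives ozone, alkyllithium, nickel catalysis, DDQ and the acidic reduction medium.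

Step 6
Reactants: 11 (R)-tert-butyldimethyl[(4-methylhex-5-en-1-yl)oxy]silane
Product: 12 (R)-5-(tert-butyldimethylsilyloxy)-2-methylpentanal
Conditions: O3, CH2Cl2, −78 °C; PPh3, −78 °C → rt
Reagents that add atoms: ozone, [O-][O+]=O
Why: Ozonolysis of the vinyl group with neutral phosphine work-up gives the α-stereogenic aldehyde without exposure to acid or base, so C4 should not epimerise.

Step 7
Reactants: 12 (R)-5-(tert-butyldimethylsilyloxy)-2-methylpentanal
Product: 13 (R)-tert-butyl[(6,6-dibromo-4-methylhex-5-en-1-yl)oxy]dimethylsilane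
Conditions: CBr4, PPh3, Zn, CH2Cl2, rt
Reagents that add atoms: carbon tetrabromide, BrC(Br)(Br)Br
Why: The first stage of the Corey–Fuchs reaction (Wittig-type dibromo-olefination) runs under neutral, zinc-buffered conditions that should not epimerise the α-methyl aldehyde.

Step 8
Reactants: 13 (R)-tert-butyl[(6,6-dibromo-4-methylhex-5-en-1-yl)oxy]dimethylsilane
Product: 15 (R)-tert-butyldimethyl{[4-methyl-6-(trimethylsilyl)hex-5-yn-1-yl]oxy}silane, via lithium acetylide 14 (not isolated)
Conditions: n-BuLi (2.1 equiv), THF, −78 → 0 °C; TMSCl, −78 °C → rt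
Reagents that add atoms: chlorotrimethylsilane, C[Si](C)(C)Cl
Why: The second Corey–Fuchs stage (bromine–lithium exchange, Fritsch–Buttenberg–Wiechell shift, deprotonation) gives the lithium acetylide, which is silylated on carbon in the same flask.

Step 9
Reactants: 8 tert-butyl 2-[(1R,2R)-2-(4-methoxybenzyloxy)-4-oxocyclobutyl]acetate; 15 (R)-tert-butyldimethyl{[4-methyl-6-(trimethylsilyl)hex-5-yn-1-yl]oxy}silane
Product: 16 tert-butyl 2-[(1R,6R)-3-[(2R)-5-(tert-butyldimethylsilyloxy)pentan-2-yl]-6-(4-methoxybenzyloxy)-2-oxo-4-(trimethylsilyl)cyclohex-3-en-1-yl]acetate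
Conditions: Ni(cod)2 (10 mol %), PCy3 (20 mol %), 15 (1.5 equiv), toluene, 90 °C, argon
Reagents that add atoms: none
Why: Proposed new method: zerovalent nickel is expected to couple the C6 carbonyl of 8 with the alkyne of 15 oxidatively to a spiro oxanickelacyclopentene (C5–C6 bond), β-carbon elimination then opens the strained C6–C9 bond to a seven-membered nickelacycle, and C(sp3)–C(sp2) reductive elimination joins C9 to C10. The closest known reaction type is the nickel-catalysed intermolecular insertion of internal alkynes into simple 3-substituted cyclobutanones to give cyclohex-2-enones; a 2,3-disubstituted 3-alkoxycyclobutanone and an α-branched silyl alkyne have not been shown. Ring B closes by a formal (4+2) ring expansion (C6–C7–C8–C9 plus C5≡C10), paid for by cyclobutanone strain. No stereocentre is formed: C7 and C8 come from 8, C4 from 15, and the neutral, base-free medium should leave the C7 centre α to the new ketone untouched. Regiochemistry has to be right twice: the silyl group should sit on the nickel-bound carbon (steric demand and α-silyl stabilisation) so that C5 bonds to C6, and β-carbon elimination should take the unsubstituted C9 and not the branched C7. The pathway to be outrun is β-alkoxide elimination from the C9–nickel species next to the C8 ether, against which the poor leaving ability of the PMB alkoxide and the bulky electron-rich PCy3, which speeds reductive elimination, are relied on, while the tert-butyl ester cannot trap the nickel alkoxide.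

Step 10
Reactants: 16 ring B enone with PMB ether
Product: 17 tert-butyl 2-[(1R,6R)-3-[(2R)-5-(tert-butyldimethylsilyloxy)pentan-2-yl]-6-hydroxy-2-oxo-4-(trimethylsilyl)cyclohex-3-en-1-yl]acetate
Conditions: DDQ, CH2Cl2/pH 7 buffer, 0 °C
Reagents that add atoms: none
Why: Oxidative PMB cleavage by DDQ (hydride abstraction, then hydrolysis of the oxocarbenium ion) runs under buffered neutral conditions that spare both silyl groups and avoid the base that would eliminate the β-oxygen.

Step 11
Reactants: 17 β-hydroxy enone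
Product: 19 (3aS,4S,7aR)-5-[(2R)-5-(tert-butyldimethylsilyloxy)pentan-2-yl]-4-hydroxy-6-(trimethylsilyl)-3a,4,7,7a-tetrahydro-1-benzofuran-2(3H)-one, via diol ester 18 (not isolated)
Conditions: Me4NBH(OAc)3, MeCN/AcOH, −30 °C; work-up; then KOt-Bu (cat.), THF, 0 °C
Reagents that add atoms: none
Why: In the Evans–Saksena reduction the C8 hydroxyl binds boron and delivers hydride to its own face of the C6 carbonyl, so the new C6 hydroxyl ends up trans to C8–O (1,3-anti, the (6S) centre), after which catalytic tert-butoxide closes the cis hydroxy ester to the cis-fused γ-lactone (intramolecular transesterification), the trans C6 alkoxide being unable to reach the ester in the favoured conformer.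

Step 12
Reactants: 19 silyl hydroxy lactone
Product: 20 (3aS,4S,7aR)-5-[(2R)-5-(tert-butyldimethylsilyloxy)pentan-2-yl]-4-hydroxy-6-iodo-3a,4,7,7a-tetrahydro-1-benzofuran-2(3H)-one
Conditions: NIS, 2,6-lutidine, (CF3)2CHOH, 0 °C
Reagents that add atoms: N-iodosuccinimide, O=C1CCC(=O)N1I
Why: Electrophilic ipso-iododesilylation puts iodine on the silicon-bearing C10 through the β-silyl cation at C5, which is no longer α to a carbonyl now that C6 is sp3, and the ring fixes the alkene geometry.

Step 13
Reactants: 20 alkenyl iodide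
Product: 21 (3aS,4S,7aR)-5-[(2R)-5-(tert-butyldimethylsilyloxy)pentan-2-yl]-4-hydroxy-6-(hydroxymethyl)-3a,4,7,7a-tetrahydro-1-benzofuran-2(3H)-one
Conditions: Bu3SnCH2OH, Pd(PPh3)4 (cat.), dioxane, 90 °C
Reagents that add atoms: (tributylstannyl)methanol, CCCC[Sn](CCCC)(CCCC)CO
Why: Stille cross-coupling under neutral conditions transfers the hydroxymethyl group (C14) to C10 and tolerates the lactone and the free C6 hydroxyl.

Step 14
Reactants: 21 diol
Product: 22 (3aS,4S,7aR)-5-[(2R)-5-(tert-butyldimethylsilyloxy)pentan-2-yl]-6-[(tert-butyldimethylsilyloxy)methyl]-4-hydroxy-3a,4,7,7a-tetrahydro-1-benzofuran-2(3H)-one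
Conditions: TBSCl (1.1 equiv), imidazole, CH2Cl2, 0 °C
Reagents that add atoms: tert-butyldimethylsilyl chloride, CC(C)(C)[Si](C)(C)Cl
Why: Selective silylation works because the primary allylic C14 hydroxyl reacts far faster than the hindered secondary C6 hydroxyl.

Step 15
Reactants: 22 bis-silyl hydroxy lactone
Product: 25 (3aS,4S,7aR)-5-[(2R)-5-(tert-butyldimethylsilyloxy)pentan-2-yl]-6-[(tert-butyldimethylsilyloxy)methyl]-4-hydroxy-3-methylidene-3a,4,7,7a-tetrahydro-1-benzofuran-2(3H)-one, via Mannich base 23 (not isolated), via ammonium iodide 24 (not isolated)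
Conditions: LiN(i-Pr)2 (2.3 equiv), THF, −78 °C; CH2=NMe2+ I−, −78 → 0 °C; aq. NH4Cl; MeI, MeOH, rt; NaHCO3 (aq)/CH2Cl2
Reagents that add atoms: N,N-dimethylmethyleneiminium iodide (Eschenmoser's salt), C=[N+](C)C.[I-]
Why: In the Eschenmoser methylenation the lactone enolate (C6–OH held as its alkoxide) undergoes a Mannich reaction at C11, and quaternisation followed by E1cB elimination of trimethylamine gives the exocyclic C11=C13 alkene.

Step 16
Reactants: 25 α-methylene hydroxy lactone
Product: 26 (3aR,4S,7aR)-5-[(2R)-5-(tert-butyldimethylsilyloxy)pentan-2-yl]-6-[(tert-butyldimethylsilyloxy)methyl]-3-methylidene-2-oxo-2,3,3a,4,7,7a-hexahydro-1-benzofuran-4-yl (2Z)-2-methylbut-2-enoate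
Conditions: angelic acid, 2,4,6-trichlorobenzoyl chloride, Et3N, toluene, rt; then 25, toluene, 80 °C
Reagents that add atoms: angelic acid, C/C=C(/C)C(=O)O
Why: Yamaguchi-type mixed-anhydride esterification acylates the hindered C6 hydroxyl, and is chosen because it is the standard way to form angelates without Z to E isomerisation to the tiglate.

Step 17
Reactants: 26 bis-silyl angelate
Product: 27 (3aR,4S,7aR)-5-[(2R)-5-hydroxypentan-2-yl]-6-(hydroxymethyl)-3-methylidene-2-oxo-2,3,3a,4,7,7a-hexahydro-1-benzofuran-4-yl (2Z)-2-methylbut-2-enoate (CNP0106570.2)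
Conditions: HF·pyridine, pyridine/THF, 0 °C → rt
Reagents that add atoms: none
Why: Fluoride-mediated desilylation under mildly acidic buffered conditions removes both primary silyl ethers and leaves the angelate and the base-sensitive α-methylene lactone intact.

Compound list
1 | 4-methoxybenzyl alcohol | COc1ccc(CO)cc1 | starting material
2 | ethyl vinyl ether | CCOC=C | starting material
3 | 4-methoxybenzyl vinyl ether | C=COCc1ccc(OC)cc1 | intermediate
4 | 4-tert-butoxy-4-oxobutanoic acid (mono-tert-butyl succinate) | CC(C)(C)OC(=O)CCC(=O)O | starting material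
5 | tert-butyl 4-chloro-4-oxobutanoate (not isolated) | CC(C)(C)OC(=O)CCC(Cl)=O | intermediate
6 | tert-butyl 4-oxobut-3-enoate, the monoalkylketene (not isolated) | CC(C)(C)OC(=O)CC=C=O | intermediate
7 | racemic cis tert-butyl 2-[(1R*,2R*)-2-(4-methoxybenzyloxy)-4-oxocyclobutyl]acetate (racemate, one enantiomer drawn) | CC(C)(C)OC(=O)C[C@@H]1[C@H](OCc2ccc(OC)cc2)CC1=O | intermediate
8 | tert-butyl 2-[(1R,2R)-2-(4-methoxybenzyloxy)-4-oxocyclobutyl]acetate | CC(C)(C)OC(=O)C[C@@H]1[C@H](OCc2ccc(OC)cc2)CC1=O | intermediate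
9 | (R)-β-citronellene, (3R)-3,7-dimethylocta-1,6-diene | C=C[C@H](C)CCC=C(C)C | starting material
10 | (R)-4-methylhex-5-en-1-ol | C=C[C@H](C)CCCO | intermediate
11 | (R)-tert-butyldimethyl[(4-methylhex-5-en-1-yl)oxy]silane | C=C[C@H](C)CCCO[Si](C)(C)C(C)(C)C | intermediate
12 | (R)-5-(tert-butyldimethylsilyloxy)-2-methylpentanal | O=C[C@H](C)CCCO[Si](C)(C)C(C)(C)C | intermediate
13 | (R)-tert-butyl[(6,6-dibromo-4-methylhex-5-en-1-yl)oxy]dimethylsilane | BrC(Br)=C[C@H](C)CCCO[Si](C)(C)C(C)(C)C | intermediate
14 | [(3R)-6-(tert-butyldimethylsilyloxy)-3-methylhex-1-yn-1-yl]lithium (not isolated) | [Li]C#C[C@H](C)CCCO[Si](C)(C)C(C)(C)C | intermediate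
15 | (R)-tert-butyldimethyl{[4-methyl-6-(trimethylsilyl)hex-5-yn-1-yl]oxy}silane | C[Si](C)(C)C#C[C@H](C)CCCO[Si](C)(C)C(C)(C)C | intermediate
16 | tert-butyl 2-[(1R,6R)-3-[(2R)-5-(tert-butyldimethylsilyloxy)pentan-2-yl]-6-(4-methoxybenzyloxy)-2-oxo-4-(trimethylsilyl)cyclohex-3-en-1-yl]acetate | CC(C)(C)OC(=O)C[C@@H]1[C@H](OCc2ccc(OC)cc2)CC([Si](C)(C)C)=C([C@H](C)CCCO[Si](C)(C)C(C)(C)C)C1=O | intermediate
17 | tert-butyl 2-[(1R,6R)-3-[(2R)-5-(tert-butyldimethylsilyloxy)pentan-2-yl]-6-hydroxy-2-oxo-4-(trimethylsilyl)cyclohex-3-en-1-yl]acetate | CC(C)(C)OC(=O)C[C@@H]1[C@H](O)CC([Si](C)(C)C)=C([C@H](C)CCCO[Si](C)(C)C(C)(C)C)C1=O | intermediate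
18 | tert-butyl 2-[(1R,2S,6R)-3-[(2R)-5-(tert-butyldimethylsilyloxy)pentan-2-yl]-2,6-dihydroxy-4-(trimethylsilyl)cyclohex-3-en-1-yl]acetate (not isolated) | CC(C)(C)OC(=O)C[C@@H]1[C@H](O)CC([Si](C)(C)C)=C([C@H](C)CCCO[Si](C)(C)C(C)(C)C)[C@H]1O | intermediate
19 | (3aS,4S,7aR)-5-[(2R)-5-(tert-butyldimethylsilyloxy)pentan-2-yl]-4-hydroxy-6-(trimethylsilyl)-3a,4,7,7a-tetrahydro-1-benzofuran-2(3H)-one | C1C(=O)O[C@@H]2CC([Si](C)(C)C)=C([C@H](C)CCCO[Si](C)(C)C(C)(C)C)[C@@H](O)[C@H]12 | intermediate
20 | (3aS,4S,7aR)-5-[(2R)-5-(tert-butyldimethylsilyloxy)pentan-2-yl]-4-hydroxy-6-iodo-3a,4,7,7a-tetrahydro-1-benzofuran-2(3H)-one | C1C(=O)O[C@@H]2CC(I)=C([C@H](C)CCCO[Si](C)(C)C(C)(C)C)[C@@H](O)[C@H]12 | intermediate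
21 | (3aS,4S,7aR)-5-[(2R)-5-(tert-butyldimethylsilyloxy)pentan-2-yl]-4-hydroxy-6-(hydroxymethyl)-3a,4,7,7a-tetrahydro-1-benzofuran-2(3H)-one | C1C(=O)O[C@@H]2CC(CO)=C([C@H](C)CCCO[Si](C)(C)C(C)(C)C)[C@@H](O)[C@H]12 | intermediate
22 | (3aS,4S,7aR)-5-[(2R)-5-(tert-butyldimethylsilyloxy)pentan-2-yl]-6-[(tert-butyldimethylsilyloxy)methyl]-4-hydroxy-3a,4,7,7a-tetrahydro-1-benzofuran-2(3H)-one | C1C(=O)O[C@@H]2CC(CO[Si](C)(C)C(C)(C)C)=C([C@H](C)CCCO[Si](C)(C)C(C)(C)C)[C@@H](O)[C@H]12 | intermediate
23 | 3-[(dimethylamino)methyl] derivative of 22, C11 epimers (not isolated) | CN(C)CC1C(=O)O[C@@H]2CC(CO[Si](C)(C)C(C)(C)C)=C([C@H](C)CCCO[Si](C)(C)C(C)(C)C)[C@@H](O)[C@H]12 | intermediate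
24 | trimethylammonium iodide of 23 (not isolated) | C[N+](C)(C)CC1C(=O)O[C@@H]2CC(CO[Si](C)(C)C(C)(C)C)=C([C@H](C)CCCO[Si](C)(C)C(C)(C)C)[C@@H](O)[C@H]12.[I-] | intermediate
25 | (3aS,4S,7aR)-5-[(2R)-5-(tert-butyldimethylsilyloxy)pentan-2-yl]-6-[(tert-butyldimethylsilyloxy)methyl]-4-hydroxy-3-methylidene-3a,4,7,7a-tetrahydro-1-benzofuran-2(3H)-one | C=C1C(=O)O[C@@H]2CC(CO[Si](C)(C)C(C)(C)C)=C([C@H](C)CCCO[Si](C)(C)C(C)(C)C)[C@@H](O)[C@H]12 | intermediate
26 | (3aR,4S,7aR)-5-[(2R)-5-(tert-butyldimethylsilyloxy)pentan-2-yl]-6-[(tert-butyldimethylsilyloxy)methyl]-3-methylidene-2-oxo-2,3,3a,4,7,7a-hexahydro-1-benzofuran-4-yl (2Z)-2-methylbut-2-enoate | C=C1C(=O)O[C@@H]2CC(CO[Si](C)(C)C(C)(C)C)=C([C@H](C)CCCO[Si](C)(C)C(C)(C)C)[C@@H](OC(=O)/C(C)=C\C)[C@H]12 | intermediate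
27 | (3aR,4S,7aR)-5-[(2R)-5-hydroxypentan-2-yl]-6-(hydroxymethyl)-3-methylidene-2-oxo-2,3,3a,4,7,7a-hexahydro-1-benzofuran-4-yl (2Z)-2-methylbut-2-enoate (CNP0106570.2) | C=C1C(=O)O[C@@H]2CC(CO)=C([C@H](C)CCCO)[C@@H](OC(=O)/C(C)=C\C)[C@H]12 | target

Total step count: 17.
Longest linear sequence: 14 steps (from 9 through steps 4–8 and 9–17).

Steps most likely to fail

Step 9 (key step). What may go wrong: the hindered, α-branched silyl alkyne fails to enter oxidative coupling with the ketone at zerovalent nickel and oligomerises instead, or the C9–nickel intermediate loses the C8 alkoxide before the ring closes. The fallback uses known reaction types, sets out from 8 and 15 and returns at 16; it makes the same two bonds one after the other under stoichiometric control. Alkyne 15 is converted with Ti(OiPr)4 and 2 i-PrMgCl (Et2O, −78 to −50 °C) into its titanium–alkyne complex F1. This adds to the ketone of 8 through the carbon remote from silicon, the established regiochemistry for silyl alkynes, to give the oxatitanacyclopentene F2. I2 cleaves its C10–Ti bond to the tertiary (Z)-iodoalkenyl cyclobutanol F3, in which C5–C6 is made and the tert-butyl ester should not lactonise onto the hindered carbinol. Pd(OAc)2/PPh3, Cs2CO3, toluene, 80 °C then performs the ring-opening coupling of a tertiary cyclobutanol with an alkenyl halide, which is established intermolecularly and here runs within one molecule: oxidative addition of zerovalent palladium into C10–I, palladium alkoxide formation, β-carbon elimination of C6–C9 and C–C reductive elimination (C9–C10), which delivers 16. This cures a failed oxidative coupling; against alkoxide loss it only offers a different metal and ligand.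

Step 11. What may go wrong: hydride delivery from the boron-bound C8 hydroxyl to the hindered, cross-conjugated C6 carbonyl is slow, so that undirected reduction competes and facial selectivity is lost. The fallback sets out from 16 and returns at 19. The ketone is reduced before the PMB group is removed, under reagent control, by Corey–Bakshi–Shibata reduction ((R)-2-methyl-CBS-oxazaborolidine, catecholborane, toluene, −78 °C; the alkenyl branch is taken as the large group) to the (6S)-allylic alcohol F4. Buffered DDQ at 0 °C then frees the C8 hydroxyl (diol ester 18) and catalytic KOt-Bu closes the lactone to 19.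

Step 13. What may go wrong: transmetalation at the tetrasubstituted alkenylpalladium iodide, flanked by the branched side chain, is slow, so that protodeiodination and decomposition of the stannane take over. The fallback sets out from 20 and returns at 21. Palladium-catalysed formylation (Pd(PPh3)4, CO (1 atm), Bu3SnH added slowly, THF, 50 °C), in which the small CO inserts before hydride transfer, gives the enal F5. Luche reduction (NaBH4, CeCl3·7H2O, MeOH, −40 °C) then reduces the aldehyde 1,2 without touching the lactone and gives 21.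

Further compounds
F1 | step 9 | titanium–alkyne complex of 15 (diisopropoxytitanacyclopropene) | CC(C)O[Ti]1(OC(C)C)C([Si](C)(C)C)=C1[C@H](C)CCCO[Si](C)(C)C(C)(C)C
F2 | step 9 | oxatitanacyclopentene from F1 and 8 (spiro at C6) | CC(C)(C)OC(=O)C[C@@H]1[C@H](OCc2ccc(OC)cc2)CC13O[Ti](OC(C)C)(OC(C)C)C([Si](C)(C)C)=C3[C@H](C)CCCO[Si](C)(C)C(C)(C)C
F3 | step 9 | tertiary cyclobutanol of 8 carrying the (Z)-1-iodo-1-(trimethylsilyl)alkenyl group on C6 (carbinol centre undefined) | CC(C)(C)OC(=O)C[C@@H]1[C@H](OCc2ccc(OC)cc2)CC1(O)/C([C@H](C)CCCO[Si](C)(C)C(C)(C)C)=C(\I)[Si](C)(C)C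
F4 | step 11 | tert-butyl 2-[(1S,2S,6R)-3-[(2R)-5-(tert-butyldimethylsilyloxy)pentan-2-yl]-2-hydroxy-6-(4-methoxybenzyloxy)-4-(trimethylsilyl)cyclohex-3-en-1-yl]acetate | CC(C)(C)OC(=O)C[C@@H]1[C@H](OCc2ccc(OC)cc2)CC([Si](C)(C)C)=C([C@H](C)CCCO[Si](C)(C)C(C)(C)C)[C@H]1O
F5 | step 13 | (3aS,4S,7aR)-5-[(2R)-5-(tert-butyldimethylsilyloxy)pentan-2-yl]-4-hydroxy-2-oxo-2,3,3a,4,7,7a-hexahydro-1-benzofuran-6-carbaldehyde | C1C(=O)O[C@@H]2CC(C=O)=C([C@H](C)CCCO[Si](C)(C)C(C)(C)C)[C@@H](O)[C@H]12
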